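| setting | violet | red | amber |
|---|---|---|---|
| E | 0.0800 M | 0.0800 M | 0.0800 M |
| L | 0.0800 M | 0.120 M | 0.0800 M |
| time |  |  | 84 min |

- violet run (time / min: [Z] / M): 1.7: 0.00113; 2.9: 0.00338; 4.9: 0.00701; 8.4: 0.01559; 14: 0.02604; 25: 0.03860; 42: 0.04859
- red run (time / min: [Z] / M): 1.7: 0.00213; 2.9: 0.00432; 4.9: 0.01036; 8.4: 0.01937; 14: 0.03145; 25: 0.04606; 42: 0.05732

(each reading ± 2 × 10⁻⁴ M)

* the exponent of [L] in the starting rate at the charge of the violet run (at the point where two percent of the E have become Z)
* Z in the amber run at 84 min, as a share of the E charged

- Overall: E + L -> Z.
- Constant volume, constant temperature.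
- What is held in complexes is read along with the free species.
- "The second partner" is L.
- An order is taken over about fifteen percent of the charge, up and down.

The last violet reading stands at 42 min and amber is asked at 84 min, twice as late. Amber has violet's charge, so violet's curve must be carried on.

What does L do? Between 2.9 min and 8.4 min, red gains 1.23 times as much Z as violet, on 1.50 times the L. Over that step in L, I read an exponent of 0.516.

How do you carry violet on? Let f be the fraction of the E charged not yet turned to Z. If the rate went as f squared, one over f would rise steadily: the second-order plot. Between 25 min and 42 min, violet gives 1.93 and 2.55, so 0.0362 /min. That is the clock, the rise of one over f per minute.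

Is it steady? No. Between 14 min and 25 min it was 0.0409 /min, so it kept 0.884 of its pace.

Then what do you commit to? I let it fall by that factor once more, to 0.0320 /min, which is slower than before. That gives 74.3%.

Isn't one factor for 42.0 min a guess? Yes. An unchanged clock gives 75.4%, so the guess moves the answer by 1.1 percentage points.

The forecast says 0.55 (0.35 to 0.8) and 74% (71% to 77%), holding that “an intermediate or complex builds up first”.

The simulation gives an exponent of 0.48 and 74.1% for amber.

    E ⇌ Q + X (0.09480 /min, 3.972 /M/min)
    Q + L → Z (2.634 /M/min)
    2 E ⇌ E2, settled at all times (4.880 /M)
    2 E → Jy (0.1206 /M/min)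

Early on, at equal Z made, the red rate stands at 1.2 times the violet rate. From violet's reading at 42 min to amber's value at 84 min, the clock comes to 0.0313 /min, which is 0.865 of the late violet clock. Red's late clock, read the same way, is 0.0688 /min. Run back from 25 min, it puts f = 0.5 in red at 19.8 min, and the red flask stood there at 19.6 min.

(The data are simulated with constants of no real substance; the scatter is artificial.)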